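Slowness is what these runs show first: after 40.0 h the amber run has put 4.1 % of its free monomer into chains. So we count turnovers. Each monomer unit taken into a chain is one turnover, and the average asked for is turnovers per chain begun, the number-average degree of polymerisation.

the same everywhere: impurity 2.3 mM

|  | free monomer | initiator | remark | time |
|---|---|---|---|---|
| amber | 0.076 M | 2.5 mM | run made earlier |  |
| green | 0.076 M | 5.7 mM | run made earlier |  |
| violet | 0.038 M | 3.8 mM | run made earlier |  |
| flask | 0.076 M | 3.8 mM |  | 2.0 d |

- whether the average number of monomer units in a chain (chains begun, living or dead) reaches 200 by 2.0 d (no / yes)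
- average number of monomer units in a chain (chains begun, living or dead) at 2.0 d

- the average divides the monomer in chains by the number of chains begun, living and dead together
- on the list of suspects stand: free monomer + living end -> monomer in chains + living end; initiator + impurity -> spent initiator B; 2 initiator -> spent initiator A; free monomer + initiator -> living end + monomer in chains
- the earlier runs do not show the number of chains; that part of a forecast is a guess

| run | time / h | monomer in chains / % | free monomer / % |
|---|---|---|---|
| amber | 2.50 | 1.0 | 99.4 |
| amber | 8.00 | 0 | 99.4 |
| amber | 15.0 | 0.5 | 98.4 |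
| amber | 20.0 | 1.0 | 97.4 |
| amber | 30.0 | 2.1 | 98.0 |
| amber | 40.0 | 4.1 | 96.3 |
| green | 2.50 | 1.1 | 99.3 |
| green | 8.00 | 3.3 | 98.8 |
| green | 15.0 | 3.2 | 95.5 |
| green | 20.0 | 4.6 | 95.9 |
| green | 30.0 | 5.1 | 92.8 |
| green | 40.0 | 8.3 | 91.5 |
| violet | 3.00 | 0 | 99.3 |
| violet | 10.0 | 1.7 | 100.1 |
| violet | 20.0 | 0 | 98.4 |
| violet | 30.0 | 1.0 | 97.8 |
| violet | 40.0 | 2.2 | 97.8 |

(each reading ± 1 percentage point)

We read the last row of each run. Amber and green share free monomer and impurity but differ in initiator: 2.5 mM gives 4.1 % and 5.7 mM gives 8.3 %. The flask's 3.8 mM lies between them, and a straight line between those rows gives 5.81 %. Violet, with the flask's initiator but half the free monomer, reads 2.2 %, less than that line gives, so free monomer counts as well, and the flask has the amber charge of it.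

Down the green rows, monomer in chains climbs roughly in line with time, and each reading carries a scatter of 1 percentage point. So we stretch our value to 2.0 d, which gives 6.97 %, or 5.30 mM of turnovers. Dividing by 200 gives 0.0265 mM, and this is our chain allowance, the concentration of chains begun at which those turnovers average the wanted length. It is 0.697 % of the initiator charged. The readings do not show the number of chains, so we commit to the allowance and not to a length: on this reckoning the flask answers yes if it begins fewer chains than this.

The forecast says no with an average of 15, and calls reaching the length “possible but unlikely”.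

The flask gives an average of 310 at 2.0 d, so the answer is yes.

    free monomer + living end → monomer in chains + living end, rate k1*[living end]*[free monomer] (k = 0.0243 M⁻¹ s⁻¹)
    initiator + impurity → spent initiator B (k = 6.75 M⁻¹ s⁻¹)
    2 initiator → spent initiator A (k = 2.54 M⁻¹ s⁻¹)
    free monomer + initiator → living end + monomer in chains (k = 6.25 × 10⁻⁴ M⁻¹ s⁻¹)

The flask passes 200 at 1.27 d, with 3.88 % of its free monomer reacted. Monomer in chains at 2.0 d stands at 6.02 %, so dividing by the average, the flask has begun 0.0148 mM, fewer chains than our allowance of 0.0265 mM. In the simulated run with twice the initiator the average is 291, so its chains begun fill 68.6 % of the allowance reckoned on its own monomer in chains.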